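The route rests on the C9–C10 bond. Ring A of the target carries oxygen on C3 and C4 and the angular methyl on C10, para to the C3 oxygen: the pattern of a dearomatised 2-methoxy-4-methylphenol, while the C8 carbonyl marks the central carbon of an allyl unit tethered at C5. One palladium-catalysed enantioselective allylation of the phenol through its para carbon therefore closes ring B, sets the quaternary stereocentre C10 and leaves a cross-conjugated dienone with both ring-A oxygens in place and differentiated. The precursor is a free guaiacol bearing, on a two-carbon chain at C5, a 2-substituted allylic methyl carbonate.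

Key step: step 8

Remarks on the chemistry (one line each):
- Atom and ring labels are those of the target throughout: ring A = C1–C5 and C10, ring B = C5–C10, and β is the face of the C10 methyl; bicyclic names use this numbering.
- The phenol oxygen is differentiated from the first step (a silyl ether on a starting material with one free hydroxyl), because cleaving one of two neighbouring aryl methyl ethers in a 3-alkylveratrole normally removes the doubly flanked methoxy group and would give the wrong phenol.
- The exocyclic methylene from the key step is kept as the mask of the C8 carbonyl until the C4 carbinol exists: an acetal at C8 would be lost in the acid that unmasks C4, and MeMgBr could not tell two free ketones apart.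
- Assumption: 3-hydroxy-2-methoxybenzaldehyde is taken as a catalogue compound.
- Which enantiomer of the ligand leads to the (10S) dienone must be settled by experiment.

Step 1
Reactants: 1 3-hydroxy-2-methoxybenzaldehyde
Product: 2 2-methoxy-3-(triisopropylsilyloxy)benzaldehyde
Conditions: TIPSCl, imidazole, DMF, rt
Reagents that add atoms: chlorotriisopropylsilane, CC(C)[Si](Cl)(C(C)C)C(C)C
Why: Silylation of the phenol gives a bulky ether that does not direct the coming lithiation, survives organolithium reagents and is removed by fluoride at the end without harm to an allylic carbonate.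

Step 2
Reactants: 2 2-methoxy-3-(triisopropylsilyloxy)benzaldehyde
Product: 6 2-methoxy-6-methyl-3-(triisopropylsilyloxy)benzaldehyde, via lithium α-amino alkoxide 3 (not isolated), via aryllithium 4 (not isolated), via methylated α-amino alkoxide 5 (not isolated)
Conditions: HN(Me)CH2CH2NMe2, n-BuLi, THF, −20 °C; then 2; n-BuLi (3 equiv), −20 °C; MeI, −78 °C → rt; H2O
Reagents that add atoms: iodomethane, CI
Why: Comins in situ protection and directed ortho-lithiation: the chelating α-amino alkoxide steers n-BuLi to C6 of the arene, the only position ortho to it, and the hemiaminal returns the aldehyde on aqueous work-up.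

Step 3
Reactants: 6 2-methoxy-6-methyl-3-(triisopropylsilyloxy)benzaldehyde
Product: 7 [2-methoxy-6-methyl-3-(triisopropylsilyloxy)phenyl]methanol
Conditions: NaBH4, EtOH, 0 °C
Reagents that add atoms: none
Why: Borohydride reduction of the aryl aldehyde, the only reducible group, should give the benzylic alcohol.

Step 4
Reactants: 7 [2-methoxy-6-methyl-3-(triisopropylsilyloxy)phenyl]methanol
Product: 8 [3-(bromomethyl)-2-methoxy-4-methylphenoxy]triisopropylsilane
Conditions: CBr4, PPh3, CH2Cl2, 0 °C
Reagents that add atoms: carbon tetrabromide, BrC(Br)(Br)Br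
Why: Appel bromination is neutral, so the aryl silyl ether is spared and the electron-rich benzylic bromide is obtained for the C–C coupling.

Step 5
Reactants: 8 [3-(bromomethyl)-2-methoxy-4-methylphenoxy]triisopropylsilane; 9 2-methylprop-2-en-1-ol
Product: 11 4-[2-methoxy-6-methyl-3-(triisopropylsilyloxy)phenyl]-2-methylenebutan-1-ol, via dilithiated 2-methylprop-2-en-1-ol 10 (not isolated)
Conditions: 9, n-BuLi (2 equiv), TMEDA, Et2O, 0 °C → rt; then 8, THF, −78 → 0 °C; H2O
Reagents that add atoms: 2-methylprop-2-en-1-ol (9), CC(=C)CO
Why: Alkylation of the C,O-dianion of methallyl alcohol at its allylic carbon by the benzylic bromide joins C6 to C7 and delivers the complete 2-substituted allylic alcohol in one operation.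

Step 6
Reactants: 11 4-[2-methoxy-6-methyl-3-(triisopropylsilyloxy)phenyl]-2-methylenebutan-1-ol
Product: 12 methyl 4-[2-methoxy-6-methyl-3-(triisopropylsilyloxy)phenyl]-2-methylenebutyl carbonate
Conditions: ClCO2Me, pyridine, CH2Cl2, 0 °C
Reagents that add atoms: methyl chloroformate, COC(=O)Cl
Why: Acylation of the primary allylic alcohol with a chloroformate installs the ionisable group that also supplies the base of the key step.

Step 7
Reactants: 12 methyl 4-[2-methoxy-6-methyl-3-(triisopropylsilyloxy)phenyl]-2-methylenebutyl carbonate
Product: 13 2-methoxy-4-methyl-3-[3-(methoxycarbonyloxymethyl)but-3-enyl]phenol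
Conditions: Bu4NF, AcOH, THF, 0 °C
Reagents that add atoms: none
Why: Buffered fluoride cleaves the aryl silyl ether quickly while the allylic carbonate and the alkene are inert, so the phenol is freed only immediately before cyclisation.

Step 8
Reactants: 13 2-methoxy-4-methyl-3-[3-(methoxycarbonyloxymethyl)but-3-enyl]phenol
Product: 15 (10S)-4-methoxy-10β-methyl-8-methylene-6,7,8,9-tetrahydronaphthalen-3(10H)-one, via η3-allylpalladium phenoxide 14 (not isolated)
Conditions: Pd2(dba)3·CHCl3 (2.5 mol %), DACH-phenyl Trost ligand (7.5 mol %) of the chiral sense that gives the (10S) dienone, CH2Cl2 (0.01 M), rt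
Reagents that add atoms: none
Why: Proposed new method: zerovalent palladium inserts into the allylic C–O bond of the carbonate, CO2 leaves, and the methoxide counter-ion of the resulting symmetrical 2-alkyl-η3-allyl complex takes the phenolic proton; the phenoxide then bonds through C10, the carbon para to oxygen, to an allyl terminus on the face away from the metal. The closest known reaction type is the palladium-catalysed asymmetric intramolecular allylic dearomatisation of para-substituted phenols, established for spirocyclisation (tether on the para carbon) but not for a meta tether that gives a fused ring; base-mediated para C-alkylation of phenolates to fused dienones is the racemic ancestor. Ring B is closed in the 6-exo mode: C9, the carbon attacked, lies in the new ring and the bond to palladium that is given up lies outside it. C10 is the only new stereocentre and is fixed by the chiral pocket of the bisphosphine, which makes the two faces of the flat phenoxide unequal. The step needs attack by C10 and not by oxygen or by C4: an O–C9 bond would demand an eight-membered ring and allyl aryl ethers re-ionise under the catalyst, whereas C4 is hemmed in by the tether and its own methoxy group and carries the smaller share of the phenoxide HOMO, and the methyl on C10 stops the product from tautomerising back to an arene. High dilution keeps intermolecular O-allylation down.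

Step 9
Reactants: 15 (10S)-4-methoxy-10β-methyl-8-methylene-6,7,8,9-tetrahydronaphthalen-3(10H)-one
Product: 17 4-methoxy-10β-methyl-8-methylene-1,2,6,7,8,9-hexahydronaphthalen-3(10H)-one, via copper dienolate 16 (not isolated)
Conditions: [(Ph3P)CuH]6 (0.3 equiv), H2O (2 equiv), THF, rt
Reagents that add atoms: none
Why: Conjugate reduction with the phosphine copper hydride hexamer should deliver hydride only to C1, the unsubstituted β-carbon of the cross-conjugated dienone, leaving the fully substituted C5 terminus, the carbonyl and the isolated exocyclic alkene untouched.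

Step 10
Reactants: 17 4-methoxy-10β-methyl-8-methylene-1,2,6,7,8,9-hexahydronaphthalen-3(10H)-one
Product: 18 4-methoxy-10β-methyl-8-methylene-1,2,3,6,7,8,9,10-octahydronaphthalen-3β-ol
Conditions: NaBH4, CeCl3·7H2O, MeOH, −78 → −20 °C
Reagents that add atoms: none
Why: Luche 1,2-reduction: hydride should add to C3 axially from the α face of the half-chair, as in 10β-methyl Δ4-3-ketones, which sets the pseudo-equatorial 3β-alcohol.

Step 11
Reactants: 18 4-methoxy-10β-methyl-8-methylene-1,2,3,6,7,8,9,10-octahydronaphthalen-3β-ol
Product: 19 tert-butyl[(4-methoxy-10β-methyl-8-methylene-1,2,3,6,7,8,9,10-octahydronaphthalen-3β-yl)oxy]dimethylsilane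
Conditions: TBSCl, imidazole, DMF, rt
Reagents that add atoms: tert-butyldimethylsilyl chloride, CC(C)(C)[Si](C)(C)Cl
Why: Silylation under basic conditions spares the enol ether, and the ether blocks enediol tautomerism of the α-ketol formed next and tolerates Grignard and enolate chemistry.

Step 12
Reactants: 19 tert-butyl[(4-methoxy-10β-methyl-8-methylene-1,2,3,6,7,8,9,10-octahydronaphthalen-3β-yl)oxy]dimethylsilane
Product: 20 3β-(tert-butyldimethylsilyloxy)-10β-methyl-8-methylene-5α-decahydronaphthalen-4-one
Conditions: 1 M HCl, THF, 0 °C → rt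
Reagents that add atoms: water, O
Why: Acid hydrolysis of the enol ether: C5 should be protonated on the α face, opposite to the C10 methyl, and the trans ring fusion (5α-H) with an equatorial 3β-silyloxy group is also the arrangement favoured when the ketone enolises under the same acid.

Step 13
Reactants: 20 3β-(tert-butyldimethylsilyloxy)-10β-methyl-8-methylene-5α-decahydronaphthalen-4-one; 21 methylmagnesium bromide
Product: 22 3β-(tert-butyldimethylsilyloxy)-4α,10β-dimethyl-8-methylene-5α-decahydronaphthalen-4β-ol
Conditions: MeMgBr, THF, −78 → 0 °C; H2O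
Reagents that add atoms: methylmagnesium bromide (21), C[Mg]Br
Why: Grignard addition to the C4 ketone: the axial (β) approach is blocked by the syn-axial C10 methyl, so methyl should enter equatorially on the α face and give the 4α-methyl 4β-carbinol.

Step 14
Reactants: 22 3β-(tert-butyldimethylsilyloxy)-4α,10β-dimethyl-8-methylene-5α-decahydronaphthalen-4β-ol
Product: 24 3β-(tert-butyldimethylsilyloxy)-4β-hydroxy-4α,10β-dimethyl-5α-decahydronaphthalen-8-one, via spiro ozonide 23 (not isolated)
Conditions: O3, CH2Cl2, −78 °C; PPh3, −78 °C → rt
Reagents that add atoms: ozone, [O-][O+]=O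
Why: Ozonolysis with reductive work-up converts the only alkene present, the exocyclic methylene that has masked C8, into the C8 ketone.

Step 15
Reactants: 24 3β-(tert-butyldimethylsilyloxy)-4β-hydroxy-4α,10β-dimethyl-5α-decahydronaphthalen-8-one; 25 acetone
Product: 27 3β-(tert-butyldimethylsilyloxy)-4β-hydroxy-7-(2-hydroxypropan-2-yl)-4α,10β-dimethyl-5α-decahydronaphthalen-8-one (C7 epimers), via dilithium enolate 26 (not isolated)
Conditions: LiN(i-Pr)2 (2.2 equiv), THF, −78 °C; acetone, −78 °C; AcOH
Reagents that add atoms: acetone (25), CC(C)=O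
Why: Kinetic enolate formation and aldol addition: once the tertiary alkoxide has formed, the amide base should remove a proton from C7 and not from C9, which is neopentyl next to quaternary C10, and the enolate adds to acetone; the C7 configuration is immaterial because the next step makes C7 trigonal.

Step 16
Reactants: 27 3β-(tert-butyldimethylsilyloxy)-4β-hydroxy-7-(2-hydroxypropan-2-yl)-4α,10β-dimethyl-5α-decahydronaphthalen-8-one (C7 epimers)
Product: 29 3β-(tert-butyldimethylsilyloxy)-4β-hydroxy-5α-eudesm-7(11)-en-8-one, via tertiary mesylate 28 (not isolated)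
Conditions: MsCl, Et3N, CH2Cl2, 0 °C; DBU, rt
Reagents that add atoms: none
Why: Sulfonylation of the side-chain carbinol followed by E1cB elimination through the ketone enolate should give the conjugated isopropylidene ketone, while the C4 hydroxyl (axial, syn to the C10 methyl and flanked by the silyloxy group) is too hindered to be sulfonylated.

Step 17
Reactants: 29 3β-(tert-butyldimethylsilyloxy)-4β-hydroxy-5α-eudesm-7(11)-en-8-one
Product: 30 3β,4β-dihydroxy-5α-eudesm-7(11)-en-8-one
Conditions: Bu4NF, THF, 0 °C → rt
Reagents that add atoms: none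
Why: Fluoride cleavage of the secondary silyl ether frees the cis-3β,4β-diol at a stage where no ester is present that could migrate.

Step 18
Reactants: 30 3β,4β-dihydroxy-5α-eudesm-7(11)-en-8-one; 31 angelic acid
Product: 33 3β-angeloyloxy-4β-hydroxy-5α-eudesm-7(11)-en-8-one, via angelic 2,4,6-trichlorobenzoic anhydride 32 (not isolated)
Conditions: 31, 2,4,6-trichlorobenzoyl chloride, Et3N, toluene, rt; then 30, 80 °C
Reagents that add atoms: angelic acid (31), C/C=C(/C)C(=O)O
Why: Yamaguchi-type esterification through the mixed anhydride should acylate the equatorial secondary 3β-hydroxyl and not the tertiary one, and it avoids the nucleophilic catalysts that isomerise the (Z)-ester to the tiglate.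

Step 19
Reactants: 33 3β-angeloyloxy-4β-hydroxy-5α-eudesm-7(11)-en-8-one
Product: 34 4β-acetoxy-3β-angeloyloxy-5α-eudesm-7(11)-en-8-one
Conditions: Ac2O, Sc(OTf)3 (5 mol %), MeCN, −20 °C
Reagents that add atoms: acetic anhydride, CC(=O)OC(C)=O
Why: Lewis acid catalysed acylation with the anhydride is strong enough for the hindered axial tertiary alcohol at low temperature, where elimination and isomerisation of the angelate are slow, and C4 keeps its configuration because its C–O bond is not broken.

Compound list
1 | 3-hydroxy-2-methoxybenzaldehyde | COc1c(O)cccc1C=O | starting material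
2 | 2-methoxy-3-(triisopropylsilyloxy)benzaldehyde | COc1c(O[Si](C(C)C)(C(C)C)C(C)C)cccc1C=O | intermediate
3 | lithium α-amino alkoxide from 2 and lithium N-[2-(dimethylamino)ethyl]-N-methylamide | COc1c(O[Si](C(C)C)(C(C)C)C(C)C)cccc1C(O[Li])N(C)CCN(C)C | intermediate
4 | aryllithium (6-lithio derivative of 3) | COc1c(O[Si](C(C)C)(C(C)C)C(C)C)ccc([Li])c1C(O[Li])N(C)CCN(C)C | intermediate
5 | methylated α-amino alkoxide (6-methyl derivative of 3) | COc1c(O[Si](C(C)C)(C(C)C)C(C)C)ccc(C)c1C(O[Li])N(C)CCN(C)C | intermediate
6 | 2-methoxy-6-methyl-3-(triisopropylsilyloxy)benzaldehyde | COc1c(O[Si](C(C)C)(C(C)C)C(C)C)ccc(C)c1C=O | intermediate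
7 | [2-methoxy-6-methyl-3-(triisopropylsilyloxy)phenyl]methanol | COc1c(O[Si](C(C)C)(C(C)C)C(C)C)ccc(C)c1CO | intermediate
8 | [3-(bromomethyl)-2-methoxy-4-methylphenoxy]triisopropylsilane | COc1c(O[Si](C(C)C)(C(C)C)C(C)C)ccc(C)c1CBr | intermediate
9 | 2-methylprop-2-en-1-ol | CC(=C)CO | starting material
10 | dilithiated 2-methylprop-2-en-1-ol (C,O-dianion) | [Li]CC(=C)CO[Li] | intermediate
11 | 4-[2-methoxy-6-methyl-3-(triisopropylsilyloxy)phenyl]-2-methylenebutan-1-ol | COc1c(O[Si](C(C)C)(C(C)C)C(C)C)ccc(C)c1CCC(=C)CO | intermediate
12 | methyl 4-[2-methoxy-6-methyl-3-(triisopropylsilyloxy)phenyl]-2-methylenebutyl carbonate | COC(=O)OCC(=C)CCc1c(C)ccc(O[Si](C(C)C)(C(C)C)C(C)C)c1OC | intermediate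
13 | 2-methoxy-4-methyl-3-[3-(methoxycarbonyloxymethyl)but-3-enyl]phenol | COC(=O)OCC(=C)CCc1c(C)ccc(O)c1OC | intermediate
14 | η3-allylpalladium phenoxide zwitterion (drawn as the σ-allyl form, ligand omitted) | COc1c([O-])ccc(C)c1CCC(=C)C[Pd+] | intermediate
15 | (10S)-4-methoxy-10β-methyl-8-methylene-6,7,8,9-tetrahydronaphthalen-3(10H)-one | COC1=C2CCC(=C)C[C@@]2(C)C=CC1=O | intermediate
16 | copper dienolate of 17 (phosphine omitted) | [Cu]OC1=CC[C@]2(C)CC(=C)CCC2=C1OC | intermediate
17 | 4-methoxy-10β-methyl-8-methylene-1,2,6,7,8,9-hexahydronaphthalen-3(10H)-one | O=C1CC[C@]2(C)CC(=C)CCC2=C1OC | intermediate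
18 | 4-methoxy-10β-methyl-8-methylene-1,2,3,6,7,8,9,10-octahydronaphthalen-3β-ol | O[C@H]1CC[C@]2(C)CC(=C)CCC2=C1OC | intermediate
19 | tert-butyl[(4-methoxy-10β-methyl-8-methylene-1,2,3,6,7,8,9,10-octahydronaphthalen-3β-yl)oxy]dimethylsilane | CC(C)(C)[Si](C)(C)O[C@H]1CC[C@]2(C)CC(=C)CCC2=C1OC | intermediate
20 | 3β-(tert-butyldimethylsilyloxy)-10β-methyl-8-methylene-5α-decahydronaphthalen-4-one (trans-fused) | CC(C)(C)[Si](C)(C)O[C@H]1CC[C@]2(C)CC(=C)CC[C@H]2C1=O | intermediate
21 | methylmagnesium bromide | C[Mg]Br | starting material
22 | 3β-(tert-butyldimethylsilyloxy)-4α,10β-dimethyl-8-methylene-5α-decahydronaphthalen-4β-ol | CC(C)(C)[Si](C)(C)O[C@H]1CC[C@]2(C)CC(=C)CC[C@H]2[C@@]1(C)O | intermediate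
23 | spiro ozonide (1,2,4-trioxolane) at C8 of 22 | CC(C)(C)[Si](C)(C)O[C@H]1CC[C@]2(C)CC3(OCOO3)CC[C@H]2[C@@]1(C)O | intermediate
24 | 3β-(tert-butyldimethylsilyloxy)-4β-hydroxy-4α,10β-dimethyl-5α-decahydronaphthalen-8-one | CC(C)(C)[Si](C)(C)O[C@H]1CC[C@]2(C)CC(=O)CC[C@H]2[C@@]1(C)O | intermediate
25 | acetone | CC(C)=O | starting material
26 | dilithium enolate (C4 alkoxide, C7–C8 enolate) of 24 | CC(C)(C)[Si](C)(C)O[C@H]1CC[C@]2(C)CC(O[Li])=CC[C@H]2[C@@]1(C)O[Li] | intermediate
27 | 3β-(tert-butyldimethylsilyloxy)-4β-hydroxy-7-(2-hydroxypropan-2-yl)-4α,10β-dimethyl-5α-decahydronaphthalen-8-one (C7 epimers) | CC(C)(C)[Si](C)(C)O[C@H]1CC[C@]2(C)CC(=O)C(C(C)(C)O)C[C@H]2[C@@]1(C)O | intermediate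
28 | tertiary mesylate of 27 | CC(C)(C)[Si](C)(C)O[C@H]1CC[C@]2(C)CC(=O)C(C(C)(C)OS(C)(=O)=O)C[C@H]2[C@@]1(C)O | intermediate
29 | 3β-(tert-butyldimethylsilyloxy)-4β-hydroxy-5α-eudesm-7(11)-en-8-one | CC(C)(C)[Si](C)(C)O[C@H]1CC[C@]2(C)CC(=O)C(=C(C)C)C[C@H]2[C@@]1(C)O | intermediate
30 | 3β,4β-dihydroxy-5α-eudesm-7(11)-en-8-one | O[C@H]1CC[C@]2(C)CC(=O)C(=C(C)C)C[C@H]2[C@@]1(C)O | intermediate
31 | angelic acid, (Z)-2-methylbut-2-enoic acid | C/C=C(/C)C(=O)O | starting material
32 | angelic 2,4,6-trichlorobenzoic anhydride | C/C=C(/C)C(=O)OC(=O)c1c(Cl)cc(Cl)cc1Cl | intermediate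
33 | 3β-angeloyloxy-4β-hydroxy-5α-eudesm-7(11)-en-8-one | C/C=C(/C)C(=O)O[C@H]1CC[C@]2(C)CC(=O)C(=C(C)C)C[C@H]2[C@@]1(C)O | intermediate
34 | 4β-acetoxy-3β-angeloyloxy-5α-eudesm-7(11)-en-8-one, CNP0141494.2 | C/C=C(/C)C(=O)O[C@H]1CC[C@]2(C)CC(=O)C(=C(C)C)C[C@H]2[C@@]1(C)OC(C)=O | target

Total step count: 19. Longest linear sequence: 19 steps (1 to 34); the other starting materials enter as single reagents.

Steps most likely to fail

Step 8 (proposed new method). The cyclisation may go astray by bonding through oxygen or C4, by intermolecular allylation, by poor discrimination of the phenoxide faces, or by re-ionisation of the new allylic C9–C10 bond with erosion of enantiopurity. The fallback sets out from 11 and uses classical phenolate alkylation. Alcohol 11 is converted with CBr4 and PPh3 into the allylic bromide F1. The silyl ether is cleaved with Bu4NF and AcOH to the bromophenol F2. KOt-Bu in t-BuOH at high dilution then effects intramolecular para C-alkylation of the phenolate, the established way to fused cross-conjugated dienones, and gives the racemic dienone F3. Preparative chromatography on a chiral stationary phase separates the enantiomers and the route is rejoined at 15.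

Step 12. Protonation of C5 may occur on the wrong face, equilibration may favour the cis-fused ketone, or the silyl ether may be lost in acid with subsequent enediol scrambling. The fallback sets out from 19 and delivers the ring-fusion hydrogen as a hydrogen atom instead of a proton. NBS in aqueous THF at 0 °C brominates the enol ether at C5 and water captures the oxocarbenium ion, giving the 5-bromo-4-ketone F4. Bu3SnH with AIBN in benzene at 80 °C then reduces the tertiary α-keto bromide. The planar C5 radical should take hydrogen from the stannane axially on the α face, anti to the C10 methyl, in an irreversible step, and the route is rejoined at 20.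

Step 19. The axial tertiary hydroxyl may resist acylation, C4 may ionise and eliminate, or the angelate may isomerise under the Lewis acid. The fallback sets out from 30, delivers the acetate intramolecularly and reverses the order of the esters. Diol 30 with MeC(OMe)3 and PPTS in CH2Cl2 gives the cyclic methyl orthoacetate F5. Opening with 80% aqueous AcOH at rt follows the known preference of cyclohexane-fused orthoesters for the axial ester and should give the 4β-acetoxy 3β-alcohol F6. The secondary hydroxyl of F6 is then acylated with the preformed mixed anhydride 32 in toluene at 80 °C without added amine, to limit acetyl migration, and the route is rejoined at 34.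

Further compounds
F1 | step 8 | [3-[3-(bromomethyl)but-3-enyl]-2-methoxy-4-methylphenoxy]triisopropylsilane | COc1c(O[Si](C(C)C)(C(C)C)C(C)C)ccc(C)c1CCC(=C)CBr
F2 | step 8 | 3-[3-(bromomethyl)but-3-enyl]-2-methoxy-4-methylphenol | COc1c(O)ccc(C)c1CCC(=C)CBr
F3 | step 8 | racemic 4-methoxy-10-methyl-8-methylene-6,7,8,9-tetrahydronaphthalen-3(10H)-one | COC1=C2CCC(=C)CC2(C)C=CC1=O
F4 | step 12 | 5-bromo-3β-(tert-butyldimethylsilyloxy)-10β-methyl-8-methylenedecahydronaphthalen-4-one (C5 configuration open) | CC(C)(C)[Si](C)(C)O[C@H]1CC[C@]2(C)CC(=C)CCC2(Br)C1=O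
F5 | step 19 | cyclic methyl orthoacetate of the 3β,4β-diol 30 | COC1(C)O[C@H]2CC[C@]3(C)CC(=O)C(=C(C)C)C[C@H]3[C@@]2(C)O1
F6 | step 19 | 4β-acetoxy-3β-hydroxy-5α-eudesm-7(11)-en-8-one | O[C@H]1CC[C@]2(C)CC(=O)C(=C(C)C)C[C@H]2[C@@]1(C)OC(C)=O
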